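**Retrosynthetic overview**
1. 17 ⇒ 16 ⇒ 15: the last two operations are chelation-directed cleavage of the 5-OMe group and hydrogenolysis of the two B-ring benzyl ethers.
2. 15 ⇒ 13: ring C (the pyranone) is the only ring built, and it closes last by oxidative cyclisation of a 2'-hydroxychalcone. Rings A and B are bought as arenes.
3. 13 ⇒ 9 + 11: the Cα–Cβ bond comes from an intermolecular Claisen–Schmidt aldol condensation of the A-ring acetophenone with the B-ring aldehyde.
4. 9 ⇒ 7 ⇒ 1: Friedel–Crafts acetylation with ortho-demethylation of pentamethoxybenzene, which is made from 3,4,5-trimethoxyphenol by methylation, formylation, Baeyer–Villiger oxidation and methylation.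
5. 11 ⇒ 10: double O-benzylation of 2,4-dihydroxybenzaldehyde.

**Assumption:** Tamadone is an achiral flavone with no stereocentre, so "single enantiomer" has no meaning here. The only stereo-elements on the way are the racemic centres in 12 and 14 and the E-alkene in 13, and all of them are erased.

**Step 1**
Reactants: 1 3,4,5-trimethoxyphenol
Product: 2 1,2,3,5-tetramethoxybenzene
Conditions: MeI (1.5 equiv), K2CO3 (2 equiv), acetone, reflux
Reagents that add atoms: iodomethane CI
Why: Williamson O-methylation of the only acidic OH group is clean and forms no stereocentre.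

**Step 2**
Reactants: 2 1,2,3,5-tetramethoxybenzene
Product: 4 2,3,4,6-tetramethoxybenzaldehyde, via iminium salt 3 (not isolated)
Conditions: POCl3 (1.3 equiv), DMF, 0 °C → 50 °C; then ice-water, rt
Reagents that add atoms: N,N-dimethylformamide CN(C)C=O; water O
Why: Vilsmeier–Haack formylation of a strongly activated arene whose two free positions are equivalent gives a single aldehyde and no stereocentre.

**Step 3**
Reactants: 4 2,3,4,6-tetramethoxybenzaldehyde
Product: 6 2,3,4,6-tetramethoxyphenol, via aryl formate 5 (not isolated)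
Conditions: mCPBA (1.3 equiv), CH2Cl2, 0 °C → rt; concentrate; then NaOH, MeOH/H2O, rt (under N2); HCl to pH 3
Reagents that add atoms: mCPBA OOC(=O)c1cccc(Cl)c1
Why: In this Baeyer–Villiger (Dakin-type) oxidation the electron-rich aryl group migrates exclusively, and the phenol stays masked as its formate while oxidant is present; no stereocentre is formed.

**Step 4**
Reactants: 6 2,3,4,6-tetramethoxyphenol
Product: 7 pentamethoxybenzene
Conditions: MeI (1.5 equiv), K2CO3 (2 equiv), acetone, reflux
Reagents that add atoms: iodomethane CI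
Why: Williamson O-methylation of the single phenol gives the symmetric penta-ether and forms no stereocentre.

**Step 5**
Reactants: 7 pentamethoxybenzene
Product: 9 2-hydroxy-3,4,5,6-tetramethoxyacetophenone, via pentamethoxyacetophenone 8 (not isolated)
Conditions: AcCl (1.2 equiv), AlCl3 (2.5 equiv), CH2Cl2, 0 °C → rt (TLC control); then ice/1 M HCl
Reagents that add atoms: acetyl chloride CC(=O)Cl
Why: Friedel–Crafts acylation takes the only free ring position, and carbonyl-chelated AlCl3 then cleaves one of the two equivalent ortho methyl ethers, so there is no regiochemical issue and no stereocentre.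

**Step 6**
Reactants: 10 2,4-dihydroxybenzaldehyde
Product: 11 2,4-bis(benzyloxy)benzaldehyde
Conditions: BnBr (2.4 equiv), K2CO3 (3 equiv), DMF, 70 °C
Reagents that add atoms: benzyl bromide BrCc1ccccc1
Why: Williamson benzylation in warm DMF also alkylates the hydrogen-bonded 2-OH group, giving base-stable and hydrogenolysable protection with no stereocentre.

**Step 7**
Reactants: 9 2-hydroxy-3,4,5,6-tetramethoxyacetophenone; 11 2,4-bis(benzyloxy)benzaldehyde
Product: 13 (E)-3-[2,4-bis(benzyloxy)phenyl]-1-(2-hydroxy-3,4,5,6-tetramethoxyphenyl)prop-2-en-1-one, via aldol adduct 12 (not isolated)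
Conditions: KOH (50% aq, 10 equiv), EtOH/THF, rt, 48 h; then cold 1 M HCl to pH 3
Reagents that add atoms: none
Why: In this Claisen–Schmidt aldol condensation only the methyl ketone can enolise and only the aldehyde can accept, and the racemic carbinol centre of 12 is lost by E1cB dehydration to the thermodynamically favoured E-enone.

**Step 8**
Reactants: 13 (E)-3-[2,4-bis(benzyloxy)phenyl]-1-(2-hydroxy-3,4,5,6-tetramethoxyphenyl)prop-2-en-1-one
Product: 15 2-[2,4-bis(benzyloxy)phenyl]-5,6,7,8-tetramethoxy-4H-chromen-4-one, via flavanone 14 (not isolated)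
Conditions: I2 (10 mol%), DMSO, 120 °C, 3 h; aq Na2S2O3 wash
Reagents that add atoms: none
Why: In this I2/DMSO oxidative cyclisation, oxa-Michael closure gives the racemic flavanone and iodine-mediated dehydrogenation erases its C2 centre, with DMSO as terminal oxidant, so any flavanone already present in 13 converges on the same flavone.

**Step 9**
Reactants: 15 2-[2,4-bis(benzyloxy)phenyl]-5,6,7,8-tetramethoxy-4H-chromen-4-one
Product: 16 2-(2,4-dihydroxyphenyl)-5,6,7,8-tetramethoxy-4H-chromen-4-one
Conditions: H2 (1 atm), 10% Pd/C, EtOAc/MeOH, rt, stop at full conversion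
Reagents that add atoms: none
Why: Catalytic hydrogenolysis of aryl benzyl ethers is much faster than reduction of the conjugated, trisubstituted flavone C2=C3 bond, methyl ethers are inert, and no stereocentre is formed.

**Step 10**
Reactants: 16 2-(2,4-dihydroxyphenyl)-5,6,7,8-tetramethoxy-4H-chromen-4-one
Product: 17 Tamadone, 2-(2,4-dihydroxyphenyl)-5-hydroxy-6,7,8-trimethoxy-4H-chromen-4-one
Conditions: BCl3 (1 M in CH2Cl2, 4 equiv), CH2Cl2, −78 → 0 °C; then 1 M aq HCl, rt
Reagents that add atoms: none
Why: In this chelation-controlled Lewis-acid ether cleavage boron bridges C4=O and the peri 5-OMe in a six-membered chelate, so only that methyl group leaves at or below 0 °C (two equivalents are held by the free phenols), and any Wessely–Moser-type reclosure would be degenerate because the opened A ring is symmetric.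

**Compound list**
1 | 3,4,5-trimethoxyphenol | COc1cc(O)cc(OC)c1OC | starting material
2 | 1,2,3,5-tetramethoxybenzene | COc1cc(OC)c(OC)c(OC)c1 | intermediate
3 | dimethyl[(2,3,4,6-tetramethoxyphenyl)methylidene]ammonium chloride | COc1cc(OC)c(C=[N+](C)C)c(OC)c1OC.[Cl-] | intermediate
4 | 2,3,4,6-tetramethoxybenzaldehyde | COc1cc(OC)c(C=O)c(OC)c1OC | intermediate
5 | 2,3,4,6-tetramethoxyphenyl formate | COc1cc(OC)c(OC=O)c(OC)c1OC | intermediate
6 | 2,3,4,6-tetramethoxyphenol | COc1cc(OC)c(O)c(OC)c1OC | intermediate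
7 | pentamethoxybenzene | COc1cc(OC)c(OC)c(OC)c1OC | intermediate
8 | 2,3,4,5,6-pentamethoxyacetophenone | COc1c(OC)c(OC)c(C(C)=O)c(OC)c1OC | intermediate
9 | 2-hydroxy-3,4,5,6-tetramethoxyacetophenone | CC(=O)c1c(O)c(OC)c(OC)c(OC)c1OC | intermediate
10 | 2,4-dihydroxybenzaldehyde | O=Cc1ccc(O)cc1O | starting material
11 | 2,4-bis(benzyloxy)benzaldehyde | O=Cc1ccc(OCc2ccccc2)cc1OCc1ccccc1 | intermediate
12 | racemic 3-[2,4-bis(benzyloxy)phenyl]-3-hydroxy-1-(2-hydroxy-3,4,5,6-tetramethoxyphenyl)propan-1-one | COc1c(OC)c(O)c(C(=O)CC(O)c2ccc(OCc3ccccc3)cc2OCc2ccccc2)c(OC)c1OC | intermediate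
13 | (E)-3-[2,4-bis(benzyloxy)phenyl]-1-(2-hydroxy-3,4,5,6-tetramethoxyphenyl)prop-2-en-1-one | COc1c(OC)c(O)c(C(=O)/C=C/c2ccc(OCc3ccccc3)cc2OCc2ccccc2)c(OC)c1OC | intermediate
14 | racemic 2-[2,4-bis(benzyloxy)phenyl]-5,6,7,8-tetramethoxychroman-4-one | COc1c(OC)c(OC)c2c(c1OC)OC(c1ccc(OCc3ccccc3)cc1OCc1ccccc1)CC2=O | intermediate
15 | 2-[2,4-bis(benzyloxy)phenyl]-5,6,7,8-tetramethoxy-4H-chromen-4-one | COc1c(OC)c(OC)c2c(=O)cc(-c3ccc(OCc4ccccc4)cc3OCc3ccccc3)oc2c1OC | intermediate
16 | 2-(2,4-dihydroxyphenyl)-5,6,7,8-tetramethoxy-4H-chromen-4-one | COc1c(OC)c(OC)c2c(=O)cc(-c3ccc(O)cc3O)oc2c1OC | intermediate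
17 | Tamadone, 2-(2,4-dihydroxyphenyl)-5-hydroxy-6,7,8-trimethoxy-4H-chromen-4-one | COc1c(OC)c(O)c2c(=O)cc(-c3ccc(O)cc3O)oc2c1OC | target

**Total step count:** 10. **Longest linear sequence:** 9 (steps 1–5 and 7–10). Step 6 is the convergent branch.

**Three steps most likely to fail**

**Step 5.** The risk is over-demethylation or decomposition of the penta-ether by AlCl3. The fallback sets out from 7 and comes back at 9. It separates C–C bond formation from ether cleavage by using directed ortho-metalation in place of electrophilic substitution.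
- 7 is deprotonated at its only ring C–H, which is flanked by two OMe groups, with n-BuLi/TMEDA in THF at 0 °C. This gives pentamethoxyphenyllithium F1.
- Addition of N-methoxy-N-methylacetamide gives the stable tetrahedral lithium adduct F2.
- A 1 M HCl quench collapses the adduct to 8, which is isolated this time.
- BCl3 (1.1 equiv, CH2Cl2, −78 → 0 °C) then removes one of the two equivalent ortho methyl groups to give 9.

**Step 7.** The risk is a sluggish reaction between a hindered ketone and an electron-rich aldehyde, or a chalcone/flavanone mixture. The fallback sets out from 9 and 11 and comes back at 15. It bypasses 13 and step 8 by replacing the aldol with an intermolecular Claisen-type C-acylation at the correct oxidation level.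
- 11 is oxidised (NaClO2, NaH2PO4, 2-methyl-2-butene, t-BuOH/H2O) to 2,4-bis(benzyloxy)benzoic acid F3.
- This acid is converted with oxalyl chloride and catalytic DMF in CH2Cl2 into 2,4-bis(benzyloxy)benzoyl chloride F4.
- The acid chloride is added at −78 °C to 9 pre-treated with LiHMDS (3.2 equiv, THF). This gives 1-[2,4-bis(benzyloxy)phenyl]-3-(2-hydroxy-3,4,5,6-tetramethoxyphenyl)propane-1,3-dione F5.
- Catalytic p-TsOH in refluxing toluene (Dean–Stark) cyclodehydrates the diketone to 15.

**Step 10.** The risk is additional loss of the 6-OMe group, or poor behaviour of the free triphenol toward BCl3. The fallback sets out from 9 and comes back at 17. It moves the ether cleavage to the simple acetophenone and carries the future 5-OH group as a benzyl ether, so the end-game is a single hydrogenolysis.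
- 9 with BCl3 (CH2Cl2, −78 → 0 °C) gives the symmetric 2,6-dihydroxy-3,4,5-trimethoxyacetophenone F6.
- BnBr (1.05 equiv) with K2CO3 in refluxing acetone gives 2-benzyloxy-6-hydroxy-3,4,5-trimethoxyacetophenone F7.
- KOH/EtOH condensation with 11 passes through the racemic aldol adduct F8. It gives (E)-1-(2-benzyloxy-6-hydroxy-3,4,5-trimethoxyphenyl)-3-[2,4-bis(benzyloxy)phenyl]prop-2-en-1-one F9.
- I2/DMSO at 120 °C passes through the racemic flavanone F10. It gives 5-benzyloxy-2-[2,4-bis(benzyloxy)phenyl]-6,7,8-trimethoxy-4H-chromen-4-one F11.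
- H2 with Pd/C in EtOAc/MeOH removes all three benzyl groups to give 17.

**Further compounds**
F1 | step 5 | pentamethoxyphenyllithium | [Li]c1c(OC)c(OC)c(OC)c(OC)c1OC
F2 | step 5 | lithium 1-[methoxy(methyl)amino]-1-(pentamethoxyphenyl)ethan-1-olate | CC([O-])(N(C)OC)c1c(OC)c(OC)c(OC)c(OC)c1OC.[Li+]
F3 | step 7 | 2,4-bis(benzyloxy)benzoic acid | OC(=O)c1ccc(OCc2ccccc2)cc1OCc1ccccc1
F4 | step 7 | 2,4-bis(benzyloxy)benzoyl chloride | ClC(=O)c1ccc(OCc2ccccc2)cc1OCc1ccccc1
F5 | step 7 | 1-[2,4-bis(benzyloxy)phenyl]-3-(2-hydroxy-3,4,5,6-tetramethoxyphenyl)propane-1,3-dione | COc1c(OC)c(O)c(C(=O)CC(=O)c2ccc(OCc3ccccc3)cc2OCc2ccccc2)c(OC)c1OC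
F6 | step 10 | 2,6-dihydroxy-3,4,5-trimethoxyacetophenone | CC(=O)c1c(O)c(OC)c(OC)c(OC)c1O
F7 | step 10 | 2-benzyloxy-6-hydroxy-3,4,5-trimethoxyacetophenone | CC(=O)c1c(O)c(OC)c(OC)c(OC)c1OCc1ccccc1
F8 | step 10 | racemic 1-(2-benzyloxy-6-hydroxy-3,4,5-trimethoxyphenyl)-3-[2,4-bis(benzyloxy)phenyl]-3-hydroxypropan-1-one | COc1c(OC)c(O)c(C(=O)CC(O)c2ccc(OCc3ccccc3)cc2OCc2ccccc2)c(OCc2ccccc2)c1OC
F9 | step 10 | (E)-1-(2-benzyloxy-6-hydroxy-3,4,5-trimethoxyphenyl)-3-[2,4-bis(benzyloxy)phenyl]prop-2-en-1-one | COc1c(OC)c(O)c(C(=O)/C=C/c2ccc(OCc3ccccc3)cc2OCc2ccccc2)c(OCc2ccccc2)c1OC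
F10 | step 10 | racemic 5-benzyloxy-2-[2,4-bis(benzyloxy)phenyl]-6,7,8-trimethoxychroman-4-one | COc1c(OC)c(OCc2ccccc2)c2c(c1OC)OC(c1ccc(OCc3ccccc3)cc1OCc1ccccc1)CC2=O
F11 | step 10 | 5-benzyloxy-2-[2,4-bis(benzyloxy)phenyl]-6,7,8-trimethoxy-4H-chromen-4-one | COc1c(OC)c(OCc2ccccc2)c2c(=O)cc(-c3ccc(OCc4ccccc4)cc3OCc3ccccc3)oc2c1OC
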